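**Plan**
- Retrosynthesis: after the phenol protecting groups and the C4 oxidation level are adjusted, the first cut is the O1–C8a aryl ether bond of ring C; the second is the C3–C4 bond (aldol); the last are the ring A–C4 bond (a formyl group) and the ring A–geranyl bond at C6.
- Enabling feature: O1 bridges the C2 carbinol carbon and C8a of ring A, so ring C can be closed at the aryl–oxygen bond from a C8a chloride, while the C2–O bond, already present as a secondary alcohol, is left alone.
- Forward: rings A and B come from the starting materials. Ring A is geranylated between its two ethers and formylated next to chlorine by two directed lithiations, the three-carbon chain is joined by aldol addition of the ring B methyl ketone, and ring C is closed last by palladium-catalysed etherification.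
- Stereochemistry: C2 (S) is the only stereocentre of the target. It is set by ruthenium-catalysed asymmetric transfer hydrogenation of the aryl ketone (step 7) and retained in the ring closure.
- End game: desilylation, oxidation of C4 to the ketone and mild acidic removal of the four MOM groups.

Key step: step 8

Remark: C4 is formed racemic in the aldol step and is carried as a mixture of both epimers from step 5 to step 9 (SMILES without a descriptor at that carbon); oxidation in step 10 removes this centre.
Abbreviations: MOM = methoxymethyl; TBS = tert-butyldimethylsilyl; geranyl = (2E)-3,7-dimethylocta-2,6-dien-1-yl.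

**Step 1**
Reactants: 1 5-chlororesorcinol
Product: 2 1-chloro-3,5-bis(methoxymethoxy)benzene
Conditions: NaH, MOMCl, DMF, 0 °C to rt
Reagents that add atoms: chloromethyl methyl ether (MOMCl), COCCl
Why: Williamson-type O-alkylation of the two sodium phenoxides gives the bis-MOM ether, whose acetal oxygens later direct both lithiations and tolerate base and zerovalent palladium.

**Step 2**
Reactants: 2 1-chloro-3,5-bis(methoxymethoxy)benzene; 3 geranyl bromide
Product: 6 geranylated chloroarene (5-chloro-2-geranyl-1,3-bis(methoxymethoxy)benzene), via aryllithium 4 (not isolated), via arylcopper 5 (not isolated)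
Conditions: n-BuLi, THF, −20 to 0 °C; CuI, −40 °C; geranyl bromide, −40 °C to rt
Reagents that add atoms: none
Why: Directed ortho-metalation should occur at the carbon flanked by both MOM ethers (para to chlorine, so no aryne can form), and transmetalation to copper followed by SN2 allylation with geranyl bromide should give the linear product with the E olefin intact.

**Step 3**
Reactants: 6 geranylated chloroarene
Product: 9 aldehyde (6-chloro-3-geranyl-2,4-bis(methoxymethoxy)benzaldehyde), via aryllithium 7 (not isolated), via lithium hemiaminal alkoxide 8 (not isolated)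
Conditions: n-BuLi, TMEDA, THF, −78 °C; DMF, −78 °C; then H2O
Reagents that add atoms: N,N-dimethylformamide, CN(C)C=O
Why: A second directed ortho-metalation at one of the two equivalent ring positions between OMOM and Cl, held at −78 °C so that LiCl is not lost, followed by formylation with DMF (Bouveault-type) should place the aldehyde next to chlorine.

**Step 4**
Reactants: 10 3',4'-dihydroxyacetophenone
Product: 11 3',4'-bis(methoxymethoxy)acetophenone
Conditions: MOMCl, K2CO3, acetone, rt
Reagents that add atoms: chloromethyl methyl ether (MOMCl), COCCl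
Why: Williamson O-alkylation of the catechol phenoxides under weakly basic conditions protects ring B without enolising the methyl ketone.

**Step 5**
Reactants: 11 3',4'-bis(methoxymethoxy)acetophenone; 9 aldehyde
Product: 13 aldol adduct (rac-3-[6-chloro-3-geranyl-2,4-bis(methoxymethoxy)phenyl]-3-hydroxy-1-[3,4-bis(methoxymethoxy)phenyl]propan-1-one), via lithium enolate 12 (not isolated)
Conditions: LiN(i-Pr)2, THF, −78 °C; then 9, −78 °C; AcOH quench at −78 °C
Reagents that add atoms: none
Why: Directed aldol addition of the preformed lithium enolate to the non-enolisable aldehyde forms the C3–C4 bond, the cold acidic quench suppressing retro-aldol and dehydration; the new carbinol centre (C4) is racemic and is later oxidised away.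

**Step 6**
Reactants: 13 aldol adduct
Product: 14 silyl ether (rac-3-(tert-butyldimethylsilyloxy)-3-[6-chloro-3-geranyl-2,4-bis(methoxymethoxy)phenyl]-1-[3,4-bis(methoxymethoxy)phenyl]propan-1-one)
Conditions: TBSOTf, 2,6-lutidine, CH2Cl2, −78 °C
Reagents that add atoms: tert-butyldimethylsilyl triflate, CC(C)(C)[Si](C)(C)OS(=O)(=O)C(F)(F)F
Why: Silylation of the hindered secondary alcohol with a silyl triflate and a hindered pyridine base is fast at −78 °C, leaves the aryl MOM ethers untouched, and blocks both retro-aldol and any later participation of the C4 oxygen.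

**Step 7**
Reactants: 14 silyl ether
Product: 15 (1S)-3-(tert-butyldimethylsilyloxy)-3-[6-chloro-3-geranyl-2,4-bis(methoxymethoxy)phenyl]-1-[3,4-bis(methoxymethoxy)phenyl]propan-1-ol, both C3 epimers
Conditions: RuCl[(S,S)-TsDPEN](p-cymene) (2 mol%), HCO2H/Et3N (5:2), EtOAc, 35 °C
Reagents that add atoms: none
Why: Noyori asymmetric transfer hydrogenation of the aryl alkyl ketone should deliver hydride to the Re face under control of the (S,S)-TsDPEN ligand (aryl/arene CH–π recognition, as for acetophenone), giving the S carbinol that becomes C2, while the alkenes, the aryl chloride and the silyl ether are not touched.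

**Step 8**
Reactants: 15 (1S)-alcohol, both C3 epimers
Product: 16 (2S)-4-(tert-butyldimethylsilyloxy)-6-geranyl-5,7,3',4'-tetrakis(methoxymethoxy)flavan, both C4 epimers
Conditions: Pd(OAc)2 (5 mol%), 2-(di-tert-butylphosphino)-1,1'-binaphthyl (6 mol%), Cs2CO3, toluene, 80 °C
Reagents that add atoms: none
Why: Zerovalent palladium, formed in situ from Pd(OAc)2 and the phosphine, inserts into the C8a–Cl bond of ring A, the caesium alkoxide of the carbinol displaces chloride on divalent palladium to give a seven-membered aryl(alkoxo)palladium chelate, and C–O reductive elimination forms O1–C8a. The closest known reaction type is the Buchwald–Hartwig intramolecular etherification of aryl halides with tethered secondary alcohols, which gives chromans from aryl chlorides and bromides. Ring C, the six-membered pyran ring, closes in a 6-exo sense by O-arylation, the C–Cl bond that breaks lying outside the new ring. No stereocentre is created: the C2–O bond is never broken, so the S configuration from step 7 is carried over with retention, and both C4 epimers should cyclise. The step needs reductive elimination to outrun beta-hydride elimination of the benzylic alkoxide, which would give the dechlorinated ketone; the bulky di-tert-butyl biaryl phosphine and the easy six-membered closure favour the former. Site selectivity lies in the substrate, which holds a single carbon–halogen bond and a single free hydroxyl, the C4 oxygen being silylated and all phenols being MOM ethers.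

**Step 9**
Reactants: 16 (2S)-4-silyloxyflavan
Product: 17 (2S)-6-geranyl-5,7,3',4'-tetrakis(methoxymethoxy)flavan-4-ol, both C4 epimers
Conditions: Bu4NF, THF, 0 °C to rt
Reagents that add atoms: none
Why: Fluoride-mediated desilylation frees the C4 alcohol under non-acidic conditions, which matters because this benzylic position, activated by three ring A oxygens, would ionise in acid.

**Step 10**
Reactants: 17 (2S)-flavan-4-ol
Product: 18 (2S)-6-geranyl-5,7,3',4'-tetrakis(methoxymethoxy)flavanone
Conditions: Dess–Martin periodinane, NaHCO3, CH2Cl2, 0 °C to rt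
Reagents that add atoms: none
Why: Dess–Martin oxidation of the secondary benzylic alcohol converts both C4 epimers to the same ketone under buffered conditions that spare the trisubstituted alkenes and do not open the pyranone ring, so C2 keeps its configuration.

**Step 11**
Reactants: 18 (2S)-tetrakis-MOM flavanone
Product: 19 nymphaeol A ((2S)-6-geranyl-5,7,3',4'-tetrahydroxyflavanone)
Conditions: 3 M aq. HCl, MeOH, 40 °C
Reagents that add atoms: none
Why: Acid-catalysed acetal methanolysis removes the four aryl MOM groups as dimethoxymethane, and dilute acid at moderate temperature is chosen to avoid cyclisation of the geranyl olefin onto the neighbouring phenols and chalcone–flavanone equilibration at C2.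

**Compound list**
1 | 5-chlororesorcinol | Oc1cc(O)cc(Cl)c1 | starting material
2 | 1-chloro-3,5-bis(methoxymethoxy)benzene | COCOc1cc(OCOC)cc(Cl)c1 | intermediate
3 | geranyl bromide ((2E)-1-bromo-3,7-dimethylocta-2,6-diene) | CC(C)=CCC/C(C)=C/CBr | starting material
4 | 4-chloro-2,6-bis(methoxymethoxy)phenyllithium | [Li]c1c(OCOC)cc(Cl)cc1OCOC | intermediate
5 | 4-chloro-2,6-bis(methoxymethoxy)phenylcopper | [Cu]c1c(OCOC)cc(Cl)cc1OCOC | intermediate
6 | 5-chloro-2-[(2E)-3,7-dimethylocta-2,6-dien-1-yl]-1,3-bis(methoxymethoxy)benzene | CC(C)=CCC/C(C)=C/Cc1c(OCOC)cc(Cl)cc1OCOC | intermediate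
7 | 6-chloro-3-geranyl-2,4-bis(methoxymethoxy)phenyllithium | CC(C)=CCC/C(C)=C/Cc1c(OCOC)cc(Cl)c([Li])c1OCOC | intermediate
8 | lithium [6-chloro-3-geranyl-2,4-bis(methoxymethoxy)phenyl](dimethylamino)methanolate | CC(C)=CCC/C(C)=C/Cc1c(OCOC)cc(Cl)c(C(O[Li])N(C)C)c1OCOC | intermediate
9 | 6-chloro-3-[(2E)-3,7-dimethylocta-2,6-dien-1-yl]-2,4-bis(methoxymethoxy)benzaldehyde | CC(C)=CCC/C(C)=C/Cc1c(OCOC)cc(Cl)c(C=O)c1OCOC | intermediate
10 | 3',4'-dihydroxyacetophenone | CC(=O)c1ccc(O)c(O)c1 | starting material
11 | 3',4'-bis(methoxymethoxy)acetophenone | CC(=O)c1ccc(OCOC)c(OCOC)c1 | intermediate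
12 | lithium 1-[3,4-bis(methoxymethoxy)phenyl]ethenolate | [Li]OC(=C)c1ccc(OCOC)c(OCOC)c1 | intermediate
13 | rac-3-[6-chloro-3-geranyl-2,4-bis(methoxymethoxy)phenyl]-3-hydroxy-1-[3,4-bis(methoxymethoxy)phenyl]propan-1-one | CC(C)=CCC/C(C)=C/Cc1c(OCOC)cc(Cl)c(C(O)CC(=O)c2ccc(OCOC)c(OCOC)c2)c1OCOC | intermediate
14 | rac-3-(tert-butyldimethylsilyloxy)-3-[6-chloro-3-geranyl-2,4-bis(methoxymethoxy)phenyl]-1-[3,4-bis(methoxymethoxy)phenyl]propan-1-one | CC(C)=CCC/C(C)=C/Cc1c(OCOC)cc(Cl)c(C(O[Si](C)(C)C(C)(C)C)CC(=O)c2ccc(OCOC)c(OCOC)c2)c1OCOC | intermediate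
15 | (1S)-3-(tert-butyldimethylsilyloxy)-3-[6-chloro-3-geranyl-2,4-bis(methoxymethoxy)phenyl]-1-[3,4-bis(methoxymethoxy)phenyl]propan-1-ol, both C3 epimers | CC(C)=CCC/C(C)=C/Cc1c(OCOC)cc(Cl)c(c1OCOC)C(O[Si](C)(C)C(C)(C)C)C[C@H](O)c1ccc(OCOC)c(OCOC)c1 | intermediate
16 | (2S)-4-(tert-butyldimethylsilyloxy)-6-geranyl-5,7,3',4'-tetrakis(methoxymethoxy)flavan, both C4 epimers | CC(C)=CCC/C(C)=C/Cc1c(OCOC)cc2c(c1OCOC)C(O[Si](C)(C)C(C)(C)C)C[C@@H](c1ccc(OCOC)c(OCOC)c1)O2 | intermediate
17 | (2S)-6-geranyl-5,7,3',4'-tetrakis(methoxymethoxy)flavan-4-ol, both C4 epimers | CC(C)=CCC/C(C)=C/Cc1c(OCOC)cc2c(c1OCOC)C(O)C[C@@H](c1ccc(OCOC)c(OCOC)c1)O2 | intermediate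
18 | (2S)-6-geranyl-5,7,3',4'-tetrakis(methoxymethoxy)flavanone | CC(C)=CCC/C(C)=C/Cc1c(OCOC)cc2c(c1OCOC)C(=O)C[C@@H](c1ccc(OCOC)c(OCOC)c1)O2 | intermediate
19 | nymphaeol A, (2S)-6-geranyl-5,7,3',4'-tetrahydroxyflavanone | CC(C)=CCC/C(C)=C/Cc1c(O)cc2c(c1O)C(=O)C[C@@H](c1ccc(O)c(O)c1)O2 | target

**Step count**
Total: 11 steps. Longest linear sequence: 10 steps (steps 1–3 and 5–11, from 5-chlororesorcinol); step 4 is a one-step side branch.

**Steps most likely to fail**

Step 8. Beta-hydride elimination from the palladium alkoxide may overtake C–O reductive elimination, or oxidative addition at the hindered chloride may be slow, so that hydrodechlorination and carbinol oxidation consume the material. The fallback closes ring C at the other oxygen bond (O1–C2) with inversion; it sets out from ketone 14 and returns at 16. Ketone 14 would be reduced with the enantiomeric catalyst RuCl[(R,R)-TsDPEN](p-cymene) in HCO2H/Et3N to (1R)-3-(tert-butyldimethylsilyloxy)-3-[6-chloro-3-geranyl-2,4-bis(methoxymethoxy)phenyl]-1-[3,4-bis(methoxymethoxy)phenyl]propan-1-ol F1. Miyaura borylation of the aryl chloride (Pd(OAc)2, XPhos, bis(pinacolato)diboron, KOAc, dioxane, 100 °C) should give the pinacol arylboronate F2, and oxidation with NaBO3·4H2O in THF/H2O the phenol F3. Mitsunobu cyclisation (PPh3, diisopropyl azodicarboxylate, THF, 0 °C) should then displace the activated R carbinol oxygen by the phenol with inversion and give the (2S)-flavan 16.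

Step 3. The ortho-chloro aryllithium may lose LiCl (aryne formation), or the base may deprotonate the doubly activated benzylic–allylic CH2 of the geranyl chain. The fallback replaces both lithiations by electrophilic formylation and phenoxide C-alkylation; it sets out from 1 and returns at 9. Vilsmeier–Haack formylation of 1 (POCl3, DMF, MeCN, then H2O) should give 2-chloro-4,6-dihydroxybenzaldehyde F4. C-Alkylation of its phenoxide with geranyl bromide 3 in aqueous KOH at the carbon between the two hydroxyls should give 6-chloro-3-geranyl-2,4-dihydroxybenzaldehyde F5. Double MOM protection (MOMCl, i-Pr2NEt, CH2Cl2) then gives aldehyde 9.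

Step 11. Protic acid may cyclise the geranyl olefin onto the freed 5- or 7-hydroxyl, or open and reclose ring C so that the C2 configuration erodes. The fallback avoids protic acid by exchanging the acetals for silyl ethers; it sets out from 18 and returns at 19. Treatment of 18 with TMSOTf and 2,2'-bipyridyl in MeCN at 0 °C should convert the four aryl MOM ethers to the tetrakis(trimethylsilyl) ether of nymphaeol A F6, which water hydrolyses at room temperature to 19.

**Further compounds**
F1 | step 8 | (1R)-3-(tert-butyldimethylsilyloxy)-3-[6-chloro-3-geranyl-2,4-bis(methoxymethoxy)phenyl]-1-[3,4-bis(methoxymethoxy)phenyl]propan-1-ol, both C3 epimers | CC(C)=CCC/C(C)=C/Cc1c(OCOC)cc(Cl)c(c1OCOC)C(O[Si](C)(C)C(C)(C)C)C[C@@H](O)c1ccc(OCOC)c(OCOC)c1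
F2 | step 8 | (1R)-3-(tert-butyldimethylsilyloxy)-3-[3-geranyl-2,4-bis(methoxymethoxy)-6-(4,4,5,5-tetramethyl-1,3,2-dioxaborolan-2-yl)phenyl]-1-[3,4-bis(methoxymethoxy)phenyl]propan-1-ol | CC(C)=CCC/C(C)=C/Cc1c(OCOC)cc(B2OC(C)(C)C(C)(C)O2)c(c1OCOC)C(O[Si](C)(C)C(C)(C)C)C[C@@H](O)c1ccc(OCOC)c(OCOC)c1
F3 | step 8 | (1R)-3-(tert-butyldimethylsilyloxy)-3-[3-geranyl-6-hydroxy-2,4-bis(methoxymethoxy)phenyl]-1-[3,4-bis(methoxymethoxy)phenyl]propan-1-ol | CC(C)=CCC/C(C)=C/Cc1c(OCOC)cc(O)c(c1OCOC)C(O[Si](C)(C)C(C)(C)C)C[C@@H](O)c1ccc(OCOC)c(OCOC)c1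
F4 | step 3 | 2-chloro-4,6-dihydroxybenzaldehyde | O=Cc1c(O)cc(O)cc1Cl
F5 | step 3 | 6-chloro-3-[(2E)-3,7-dimethylocta-2,6-dien-1-yl]-2,4-dihydroxybenzaldehyde | CC(C)=CCC/C(C)=C/Cc1c(O)cc(Cl)c(C=O)c1O
F6 | step 11 | (2S)-6-geranyl-5,7,3',4'-tetrakis(trimethylsilyloxy)flavanone | CC(C)=CCC/C(C)=C/Cc1c(O[Si](C)(C)C)cc2c(c1O[Si](C)(C)C)C(=O)C[C@@H](c1ccc(O[Si](C)(C)C)c(O[Si](C)(C)C)c1)O2
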